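The readings are simulated with made-up constants; the scatter is artificial.

I was asked what part of the two substrates had reacted in this flask at 2.5 h, and what excess stood in the product and in what was left.

the same everywhere: precatalyst 1.4 mM; added ligand 4.2 mM
- delta: left-handed substrate 0.055 M; right-handed substrate 0.055 M; reagent 0.11 M; the very flask that is asked about, followed so far
- zeta: left-handed substrate 0.11 M; right-handed substrate 0.11 M; reagent 0.11 M; run made earlier
- flask: left-handed substrate 0.055 M; right-handed substrate 0.055 M; reagent 0.110 M; time 2.5 h

| run | time / min | left-handed substrate / % | right-handed substrate / % |
|---|---|---|---|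
| delta | 6.00 | 49.2 | 49.4 |
| delta | 15.0 | 47.3 | 48.7 |
| delta | 30.0 | 44.3 | 44.8 |
| delta | 50.0 | 39.1 | 40.3 |
| zeta | 8.00 | 49.6 | 49.9 |
| zeta | 20.0 | 46.7 | 47.6 |
| zeta | 50.0 | 40.4 | 41.3 |
| zeta | 120 | 31.6 | 31.7 |

(standard deviation of a reading: 0.5 percentage points)

- catalyst is single-handed; left-handed substrate and right-handed substrate are mirror images of each other, charged as a racemate, each of them at the stated concentration
- the numbers in the tables scatter by 0.5 percentage points (one standard deviation)
- an excess is the difference of the two amounts in percent of their sum
- an excess is below zero if the other one leads

- part of the left-handed substrate and right-handed substrate charged together that has reacted at 2.5 h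
- excess of left-handed product over right-handed product in the product at 2.5 h
- excess of right-handed substrate over left-handed substrate among what is left of the two at 2.5 h

The two hands stayed close in the readings: in the zeta run at 120 min their gap was 0.1 percentage points, inside the scatter. So I reckoned with one pool, x, the fraction of the charge left, and one rate. The gap does not touch c, which uses the sum.

The delta stretch from 30.0 min to 50.0 min gave 0.411 /h. The later zeta stretch gave 0.526 /h, more. This is the pool rate, the hourly rise of the reciprocal of x when reagent and substrates are charged equally; in zeta it is the rise of the logarithm of x over the reagent left. I started from the 79.4% left in delta at 50.0 min. Starting from the 30.0 min reading of delta instead shifted my c by 0.82 points, but taking the rate of the delta stretch shifted it by 4.6 points, more. So the rate had to be known well. The pool rate gave me c = 53.2%. I named no eP or eS from hands this close.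

The forecast said c 52%, eP 2.3% and eS 2.5%, “with left reacting slightly faster”.

The flask gave c 52.9%, eP 95.4% and eS 1.08%.

    reagent + catalyst + left-handed substrate → catalyst + left-handed product (k = 9.20 /M²/s)
    left-handed substrate ⇌ right-handed substrate (k = 0.00310 /s)
    precatalyst → catalyst (k = 6.40 × 10⁻⁴ /s)
    2 catalyst ⇌ resting dimer, settled at all times (K = 3600 /M)
    reagent + catalyst + right-handed substrate → catalyst + right-handed product (k = 0.210 /M²/s)
    catalyst + added ligand ⇌ idle complex, settled at all times (K = 500 /M)

In this flask at 1.02 h the making of left-handed product drew on left-handed substrate at 0.064 of the forward rate of its change into right-handed substrate, and the relaxation half-life of that exchange, 1.86 min, is short against 2.5 h. This is a dynamic kinetic resolution: at 2.5 h the hands in this flask stood at 47% and 48% of their charges while the product had eP 95.4%.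

In the flask with 0.028 M of reagent, a quarter of the substrates (0.255), the pool rate over the 2.16 h that delta's progress is worth gave c = 16.3%. That flask gave 16.3%, with eP 95.5%.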